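**Strategy.** The plan cuts the bond between C9, the oxygen-bearing carbon of the seven-membered ring, and C10, the methyl-bearing quaternary carbon of the cyclobutane (longipinane numbering). Because C10 is a one-carbon bridge of the bicyclo[3.1.1]heptenone (ring A plus cyclobutane) whose only exocyclic groups are methyl and C9, it can be carried as an exocyclic methylidene. A reductive 7-exo Heck cyclization of a (Z)-alkenyl iodide tethered at C5 then closes the seven-membered ring, creates the C10 stereocentre and turns the methylidene into the methyl group in one operation, leaving the C8=C9 alkene for the cis-diol. The precursor comes from (S)-pantolactone by an intramolecular vinylketene–alkene cycloaddition.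

Key step: step 15

Remark on labels and assumptions: longipinane numbering is used for the tricycle. C1 is the ketone, C2=C3 the enone alkene (C3 bears a methyl), C4 and C11 are the ring-A bridgeheads, the cyclobutane is C4–C5–C11–C10, and the seven-membered ring runs C5–C6(Me2)–C7–C8–C9–C10. The three esters are angelates, i.e. (Z)-2-methylbut-2-enoates. TBDPS is tert-butyldiphenylsilyl. (S)-Pantolactone and angelic anhydride are taken as commercial.

**Step 1**
Reactants: 1 (S)-pantolactone
Product: 2 (3S)-3-[(tert-butyldiphenylsilyl)oxy]-4,4-dimethyloxolan-2-one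
Conditions: TBDPSCl, imidazole, DMF, 40 °C
Reagents that add atoms: tert-butyl(chloro)diphenylsilane, CC(C)(C)[Si](Cl)(c1ccccc1)c1ccccc1
Why: Silylation of the secondary hydroxyl gives a bulky, non-migrating ether that carries the future C7 oxygen (stereocentre from the chiral pool) through the route.

**Step 2**
Reactants: 2 silyl-protected lactone
Product: 3 (3S)-3-[(tert-butyldiphenylsilyl)oxy]-4,4-dimethyloxolan-2-ol (lactol, both anomers)
Conditions: i-Bu2AlH (1.1 equiv), CH2Cl2, −78 °C; aqueous potassium sodium tartrate work-up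
Reagents that add atoms: none
Why: Partial hydride reduction of a lactone stops at the lactol because the tetrahedral aluminate is stable at −78 °C.

**Step 3**
Reactants: 3 lactol
Product: 4 (3R)-3-[(tert-butyldiphenylsilyl)oxy]-2,2-dimethylpent-4-yn-1-ol
Conditions: dimethyl (1-diazo-2-oxopropyl)phosphonate, K2CO3, MeOH, 0 to 23 °C
Reagents that add atoms: dimethyl (1-diazo-2-oxopropyl)phosphonate, CC(=O)C(=[N+]=[N-])P(=O)(OC)OC
Why: Seyferth–Gilbert homologation in the Ohira–Bestmann variant converts the open-chain hydroxy aldehyde in equilibrium with the lactol into the terminal alkyne (future C8 and C9) under conditions mild enough to leave the α-silyloxy centre untouched.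

**Step 4**
Reactants: 4 alkynol
Product: 5 (3S)-3-[(tert-butyldiphenylsilyl)oxy]-5-iodo-2,2-dimethylpent-4-yn-1-ol
Conditions: N-iodosuccinimide, AgNO3 (10 mol%), acetone, 23 °C, dark
Reagents that add atoms: N-iodosuccinimide, O=C1CCC(=O)N1I
Why: Silver-catalysed electrophilic iodination of a terminal alkyne gives the 1-iodoalkyne without touching the free alcohol.

**Step 5**
Reactants: 5 iodoalkyne
Product: 6 (3R,4Z)-3-[(tert-butyldiphenylsilyl)oxy]-5-iodo-2,2-dimethylpent-4-en-1-ol
Conditions: 2-nitrobenzenesulfonylhydrazide, Et3N, THF/i-PrOH, 23 °C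
Reagents that add atoms: none
Why: Diimide generated in the flask adds H2 syn to the iodoalkyne, which sets the (Z)-alkenyl iodide geometry needed for a cis alkene in the seven-membered ring.

**Step 6**
Reactants: 6 (Z)-iodoalkenol
Product: 7 (3R,4Z)-3-[(tert-butyldiphenylsilyl)oxy]-5-iodo-2,2-dimethylpent-4-enal
Conditions: Dess–Martin periodinane, NaHCO3, CH2Cl2, 0 to 23 °C
Reagents that add atoms: none
Why: Dess–Martin oxidation of the neopentyl primary alcohol gives an aldehyde that cannot enolize, so nothing is epimerized.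

**Step 7**
Reactants: 7 aldehyde
Product: 8 (5R,6Z)-5-[(tert-butyldiphenylsilyl)oxy]-7-iodo-4,4-dimethylhepta-1,6-dien-3-ol (both C3 epimers)
Conditions: CH2=CHMgBr, THF, −78 °C
Reagents that add atoms: vinylmagnesium bromide, C=C[Mg]Br
Why: Grignard 1,2-addition gives the allylic alcohol, whose new carbinol centre need not be controlled because it becomes sp2 in step 8.

**Step 8**
Reactants: 8 allylic alcohol
Product: 11 (5E,8R,9Z)-8-[(tert-butyldiphenylsilyl)oxy]-10-iodo-7,7-dimethyldeca-5,9-dien-2-one, via mixed ketal 9 (not isolated), via isopropenyl ether 10 (not isolated)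
Conditions: 2-methoxypropene (10 equiv), pyridinium p-toluenesulfonate (5 mol%), toluene, 120 °C, sealed tube
Reagents that add atoms: 2-methoxypropene, COC(C)=C
Why: Saucy–Marbet Claisen rearrangement ([3,3] shift of the allyl isopropenyl ether) delivers the γ,δ-unsaturated methyl ketone, and the chair transition state with the bulky quaternary substituent equatorial gives the E alkene (future C5–C11 bond of the cyclobutane).

**Step 9**
Reactants: 11 methyl ketone
Product: 12 methyl (2E,6E,9R,10Z)-9-[(tert-butyldiphenylsilyl)oxy]-11-iodo-3,8,8-trimethylundeca-2,6,10-trienoate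
Conditions: (MeO)2P(O)CH2CO2Me, NaH, THF, 0 to 50 °C; the minor (2Z) isomer is removed by chromatography
Reagents that add atoms: trimethyl phosphonoacetate, COC(=O)CP(=O)(OC)OC
Why: Horner–Wadsworth–Emmons olefination of a methyl ketone should favour the (2E) ester, which places the methyl group syn to the carbonyl as step 11 requires.

**Step 10**
Reactants: 12 methyl ester
Product: 13 (2E,6E,9R,10Z)-9-[(tert-butyldiphenylsilyl)oxy]-11-iodo-3,8,8-trimethylundeca-2,6,10-trienoic acid
Conditions: LiOH, THF/MeOH/H2O, 40 °C; then dilute HCl to pH 3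
Reagents that add atoms: lithium hydroxide, [Li+].[OH-]
Why: Saponification of the conjugated ester leaves the hindered silyl ether and the alkenyl iodide intact.

**Step 11**
Reactants: 13 trienoic acid
Product: 16 (1R,5R,7R)-7-[(3R,4Z)-3-[(tert-butyldiphenylsilyl)oxy]-5-iodo-2-methylpent-4-en-2-yl]-2-methylidenebicyclo[3.1.1]heptan-6-one, via acid chloride 14 (not isolated), via vinylketene 15 (not isolated)
Conditions: (COCl)2, DMF (cat.), CH2Cl2, 0 to 23 °C, evaporate; then slow addition to Et3N (5 equiv), toluene, 110 °C, 0.005 M; chromatographic separation of the diastereomer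
Reagents that add atoms: none
Why: Dehydrochlorination at the methyl group syn to the acyl group gives vinylketene 15, which undergoes the intramolecular ketene–alkene [2+2] cycloaddition with the ketene carbonyl carbon (future C10) bonding to the nearer, less hindered alkene carbon (future C11) and the α-carbon (future C4) to the neopentyl carbon (future C5), so the bridged bicyclo[3.1.1]heptan-6-one should form; suprafacial addition to the E alkene puts the side chain on C5 anti to ring A and fixes C4, C5 and C11 relative to one another, whereas the remote silyloxy centre is not expected to differentiate the two alkene faces, so the diastereomer with the mirror-image bicycle should form alongside and is removed here.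

**Step 12**
Reactants: 16 methylidene ketone
Product: 17 (1R,5R,7R)-7-[(3R,4Z)-3-[(tert-butyldiphenylsilyl)oxy]-5-iodo-2-methylpent-4-en-2-yl]-2-methylbicyclo[3.1.1]hept-2-en-6-one
Conditions: PdCl2(MeCN)2 (5 mol%), benzene, 25 °C
Reagents that add atoms: none
Why: Catalysis by divalent palladium moves the exocyclic double bond into ring A (the thermodynamically favoured trisubstituted position, as in the β- to α-pinene relationship), and no other isomer can form because the remaining allylic hydrogen is at a bridgehead.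

**Step 13**
Reactants: 17 cyclobutanone
Product: 18 (1R,5R,7R)-7-[(3R,4Z)-3-[(tert-butyldiphenylsilyl)oxy]-5-iodo-2-methylpent-4-en-2-yl]-2-methyl-6-methylidenebicyclo[3.1.1]hept-2-ene
Conditions: Ph3PCH3Br (1.3 equiv), KOt-Bu (1.2 equiv), THF, 0 °C; ylide pre-formed, then ketone added
Reagents that add atoms: methyltriphenylphosphonium bromide, C[P+](c1ccccc1)(c1ccccc1)c1ccccc1.[Br-]
Why: Wittig methylenation of the strained, non-enolizable cyclobutanone installs the methylidene carbon that becomes the C10 methyl group and removes the thermally labile β,γ-unsaturated cyclobutanone.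

**Step 14**
Reactants: 18 diene
Product: 19 (1R,5R,7S)-7-[(3R,4Z)-3-[(tert-butyldiphenylsilyl)oxy]-5-iodo-2-methylpent-4-en-2-yl]-4-methyl-6-methylidenebicyclo[3.1.1]hept-3-en-2-one
Conditions: CrO3, 3,5-dimethylpyrazole, CH2Cl2, −20 °C
Reagents that add atoms: chromium trioxide, O=[Cr](=O)=O
Why: Allylic oxidation of the ring methylene next to the trisubstituted alkene (the α-pinene to verbenone transformation) installs the C1 ketone, while the methylidene group has only bridgehead allylic hydrogens and is left alone.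

**Step 15**
Reactants: 19 alkenyl iodide with exocyclic methylidene
Product: 20 (4R,5S,7R,10R,11R)-7-[(tert-butyldiphenylsilyl)oxy]longipina-2,8-dien-1-one
Conditions: Pd(OAc)2 (10 mol%), PPh3 (25 mol%), HCO2Na (3 equiv), Et4NCl, DMF, 80 °C
Reagents that add atoms: none
Why: Zerovalent palladium inserts into the C–I bond with retention of the Z geometry, the alkenylpalladium adds syn across the exocyclic C10=CH2 bond (C9 to C10, palladium to the terminal carbon), and the resulting neopentyl-type alkylpalladium, which has no β-hydrogen, exchanges iodide for formate, loses CO2 and reductively eliminates C–H so that the former methylidene carbon becomes the C10 methyl group. The closest known reaction type is the reductive (hydride-capture) Heck cyclization of aryl and alkenyl halides onto 1,1-disubstituted alkenes to give methyl-bearing quaternary centres. The seven-membered ring closes in the 7-exo-trig mode. The only new stereocentre, C10, is controlled by the tether: the chain is anchored on C5, which sits 1,3 across the cyclobutane from C10, so C9 can reach only the face of the methylidene π bond that is cis to the C5 substituent, and the new methyl is forced to the ring-A side as in the target. The step needs exo rather than 8-endo insertion and hydride capture faster than β-carbon elimination (opening of the cyclobutane) or 3-exo insertion into the new C8=C9 bond; the 1,1-disubstituted alkene favours exo attack, and a high formate concentration with chloride additive is chosen to shorten the life of the alkylpalladium intermediate.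

**Step 16**
Reactants: 20 silyl ether
Product: 21 (4R,5S,7R,10R,11R)-7-hydroxylongipina-2,8-dien-1-one
Conditions: TBAF, THF, 40 °C
Reagents that add atoms: none
Why: Fluoride cleaves the hindered silyl ether and frees the allylic C7 hydroxyl that will direct the osmylation.

**Step 17**
Reactants: 21 allylic alcohol
Product: 22 (4R,5S,7S,8R,9S,10R,11R)-7,8,9-trihydroxylongipin-2-en-1-one
Conditions: OsO4 (5 mol%), N-methylmorpholine N-oxide, acetone/H2O, 23 °C
Reagents that add atoms: N-methylmorpholine N-oxide, C[N+]1([O-])CCOCC1; water, O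
Why: Catalytic osmylation with N-methylmorpholine N-oxide as the stoichiometric oxidant adds both hydroxyls cis to the electron-richer C8=C9 bond from the face anti to the allylic C7 hydroxyl (the usual empirical rule for allylic alcohols), which gives C8–O trans to C7–O and C9–O cis to C8–O, while the electron-poor enone alkene should react much more slowly.

**Step 18**
Reactants: 22 triol; 23 angelic anhydride (one molecule is consumed per hydroxyl, three in all)
Product: 24 (4R,5S,7S,8R,9S,10R,11R)-7,8,9-tris(angeloyloxy)longipin-2-en-1-one (CNP0330079.1)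
Conditions: LiN(SiMe3)2 (3.3 equiv in all) and angelic anhydride (4.5 equiv in all) added in three alternating portions, THF, −20 to 23 °C; sat. aq. NH4Cl quench
Reagents that add atoms: angelic anhydride (compound 23; each of the three angeloyl groups comes from a separate molecule), C/C=C(/C)C(=O)OC(=O)/C(C)=C\C
Why: Acylation of each lithium alkoxide by the anhydride, which transfers one angeloyl group per molecule and leaves as lithium angelate, needs no nucleophilic amine catalyst and should therefore esterify all three hindered hydroxyls while keeping the Z geometry of the angeloyl groups; no stereocentre is formed or touched.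

**Compound list**

1 | (S)-pantolactone, (3S)-3-hydroxy-4,4-dimethyloxolan-2-one | O=C1[C@@H](O)C(C)(C)CO1 | starting material
2 | (3S)-3-[(tert-butyldiphenylsilyl)oxy]-4,4-dimethyloxolan-2-one | O=C1[C@@H](O[Si](c2ccccc2)(c2ccccc2)C(C)(C)C)C(C)(C)CO1 | intermediate
3 | (3S)-3-[(tert-butyldiphenylsilyl)oxy]-4,4-dimethyloxolan-2-ol (anomer mixture) | OC1[C@@H](O[Si](c2ccccc2)(c2ccccc2)C(C)(C)C)C(C)(C)CO1 | intermediate
4 | (3R)-3-[(tert-butyldiphenylsilyl)oxy]-2,2-dimethylpent-4-yn-1-ol | C#C[C@@H](O[Si](c1ccccc1)(c1ccccc1)C(C)(C)C)C(C)(C)CO | intermediate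
5 | (3S)-3-[(tert-butyldiphenylsilyl)oxy]-5-iodo-2,2-dimethylpent-4-yn-1-ol | IC#C[C@@H](O[Si](c1ccccc1)(c1ccccc1)C(C)(C)C)C(C)(C)CO | intermediate
6 | (3R,4Z)-3-[(tert-butyldiphenylsilyl)oxy]-5-iodo-2,2-dimethylpent-4-en-1-ol | I/C=C\[C@@H](O[Si](c1ccccc1)(c1ccccc1)C(C)(C)C)C(C)(C)CO | intermediate
7 | (3R,4Z)-3-[(tert-butyldiphenylsilyl)oxy]-5-iodo-2,2-dimethylpent-4-enal | I/C=C\[C@@H](O[Si](c1ccccc1)(c1ccccc1)C(C)(C)C)C(C)(C)C=O | intermediate
8 | (5R,6Z)-5-[(tert-butyldiphenylsilyl)oxy]-7-iodo-4,4-dimethylhepta-1,6-dien-3-ol (C3 epimers) | I/C=C\[C@@H](O[Si](c1ccccc1)(c1ccccc1)C(C)(C)C)C(C)(C)C(O)C=C | intermediate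
9 | 2-methoxypropan-2-yl mixed ketal of 8 | I/C=C\[C@@H](O[Si](c1ccccc1)(c1ccccc1)C(C)(C)C)C(C)(C)C(OC(C)(C)OC)C=C | intermediate
10 | isopropenyl ether of 8 (allyl vinyl ether) | I/C=C\[C@@H](O[Si](c1ccccc1)(c1ccccc1)C(C)(C)C)C(C)(C)C(OC(C)=C)C=C | intermediate
11 | (5E,8R,9Z)-8-[(tert-butyldiphenylsilyl)oxy]-10-iodo-7,7-dimethyldeca-5,9-dien-2-one | I/C=C\[C@@H](O[Si](c1ccccc1)(c1ccccc1)C(C)(C)C)C(C)(C)/C=C/CCC(C)=O | intermediate
12 | methyl (2E,6E,9R,10Z)-9-[(tert-butyldiphenylsilyl)oxy]-11-iodo-3,8,8-trimethylundeca-2,6,10-trienoate | I/C=C\[C@@H](O[Si](c1ccccc1)(c1ccccc1)C(C)(C)C)C(C)(C)/C=C/CC/C(C)=C/C(=O)OC | intermediate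
13 | (2E,6E,9R,10Z)-9-[(tert-butyldiphenylsilyl)oxy]-11-iodo-3,8,8-trimethylundeca-2,6,10-trienoic acid | I/C=C\[C@@H](O[Si](c1ccccc1)(c1ccccc1)C(C)(C)C)C(C)(C)/C=C/CC/C(C)=C/C(=O)O | intermediate
14 | acid chloride of 13 | I/C=C\[C@@H](O[Si](c1ccccc1)(c1ccccc1)C(C)(C)C)C(C)(C)/C=C/CC/C(C)=C/C(=O)Cl | intermediate
15 | (6E,9R,10Z)-9-[(tert-butyldiphenylsilyl)oxy]-11-iodo-8,8-dimethyl-3-methylideneundeca-1,6,10-trien-1-one (vinylketene) | I/C=C\[C@@H](O[Si](c1ccccc1)(c1ccccc1)C(C)(C)C)C(C)(C)/C=C/CCC(=C)C=C=O | intermediate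
16 | (1R,5R,7R)-7-[(3R,4Z)-3-[(tert-butyldiphenylsilyl)oxy]-5-iodo-2-methylpent-4-en-2-yl]-2-methylidenebicyclo[3.1.1]heptan-6-one | I/C=C\[C@@H](O[Si](c3ccccc3)(c3ccccc3)C(C)(C)C)C(C)(C)[C@@H]1[C@H]2CCC(=C)[C@@H]1C2=O | intermediate
17 | (1R,5R,7R)-7-[(3R,4Z)-3-[(tert-butyldiphenylsilyl)oxy]-5-iodo-2-methylpent-4-en-2-yl]-2-methylbicyclo[3.1.1]hept-2-en-6-one | I/C=C\[C@@H](O[Si](c3ccccc3)(c3ccccc3)C(C)(C)C)C(C)(C)[C@@H]1[C@H]2CC=C(C)[C@@H]1C2=O | intermediate
18 | (1R,5R,7R)-7-[(3R,4Z)-3-[(tert-butyldiphenylsilyl)oxy]-5-iodo-2-methylpent-4-en-2-yl]-2-methyl-6-methylidenebicyclo[3.1.1]hept-2-ene | I/C=C\[C@@H](O[Si](c3ccccc3)(c3ccccc3)C(C)(C)C)C(C)(C)[C@@H]1[C@H]2CC=C(C)[C@@H]1C2=C | intermediate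
19 | (1R,5R,7S)-7-[(3R,4Z)-3-[(tert-butyldiphenylsilyl)oxy]-5-iodo-2-methylpent-4-en-2-yl]-4-methyl-6-methylidenebicyclo[3.1.1]hept-3-en-2-one | I/C=C\[C@@H](O[Si](c3ccccc3)(c3ccccc3)C(C)(C)C)C(C)(C)[C@@H]1[C@H]2C(=O)C=C(C)[C@@H]1C2=C | intermediate
20 | (4R,5S,7R,10R,11R)-7-[(tert-butyldiphenylsilyl)oxy]longipina-2,8-dien-1-one (tricycle with cis C8=C9 alkene, C10 methyl on the ring-A side) | C=1[C@@H](O[Si](c4ccccc4)(c4ccccc4)C(C)(C)C)C(C)(C)[C@@H]2[C@H]3C(=O)C=C(C)[C@@H]2[C@@]3(C)C=1 | intermediate
21 | (4R,5S,7R,10R,11R)-7-hydroxylongipina-2,8-dien-1-one | C=1[C@@H](O)C(C)(C)[C@@H]2[C@H]3C(=O)C=C(C)[C@@H]2[C@@]3(C)C=1 | intermediate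
22 | (4R,5S,7S,8R,9S,10R,11R)-7,8,9-trihydroxylongipin-2-en-1-one | O[C@@H]1[C@@H](O)C(C)(C)[C@@H]2[C@H]3C(=O)C=C(C)[C@@H]2[C@@]3(C)[C@@H]1O | intermediate
23 | angelic anhydride, (Z)-2-methylbut-2-enoic anhydride | C/C=C(/C)C(=O)OC(=O)/C(C)=C\C | starting material
24 | (4R,5S,7S,8R,9S,10R,11R)-7,8,9-tris(angeloyloxy)longipin-2-en-1-one, CNP0330079.1 | C/C=C(/C)C(=O)O[C@@H]1[C@@H](OC(=O)/C(C)=C\C)C(C)(C)[C@@H]2[C@H]3C(=O)C=C(C)[C@@H]2[C@@]3(C)[C@@H]1OC(=O)/C(C)=C\C | target

**Total step count:** 18. **Longest linear sequence:** 18 steps (from 1).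

**Steps most likely to fail**

Step 15 (key step). The alkylpalladium formed after insertion may open the four-membered ring by β-carbon elimination or insert 3-exo into the new alkene before hydride capture; the C–I bond may also be reduced before cyclization, or closure may go 8-endo. The fallback closes the same C9–C10 bond by a radical and sets out from 18. TBAF in DMF at 60 °C removes the silyl group and eliminates HI to give the propargylic alcohol (1R,5R,7R)-7-[(3R)-3-hydroxy-2-methylpent-4-yn-2-yl]-2-methyl-6-methylidenebicyclo[3.1.1]hept-2-ene F1. Dess–Martin oxidation gives the ynone F2. Fe(acac)3 and PhSiH3 in EtOH at 60 °C transfer a hydrogen atom to the exocyclic methylidene in the Markovnikov sense, and the tertiary cyclobutyl radical at C10 closes 7-endo on the terminal ynone carbon (hydrogen-atom-transfer-initiated Giese cyclization) to give longipina-2,8-dien-7-one F3, again with C9 delivered from the C5 side. Reduction with BH3·SMe2 and the catalyst (S)-1-methyl-3,3-diphenyltetrahydro-1H,3H-pyrrolo[1,2-c][1,3,2]oxazaborole (CBS reduction, quaternary C6 as the large group) gives (7R)-longipina-2,8-dien-7-ol F4. Silylation (TBDPSCl, imidazole) gives the silyl ether F5, and CrO3/3,5-dimethylpyrazole oxidation of the ring-A methylene returns to the route at 20.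

Step 11. The ketene carbonyl carbon may bond to the distal alkene carbon and give the fused instead of the bridged ring, the cyclobutanone may revert thermally, and the two alkene faces are not differentiated. The fallback sets out from 13 and uses a keteniminium salt, which adds to unactivated 1,2-disubstituted alkenes far more readily and at lower temperature than the ketene. The acid chloride 14 and dimethylamine give the N,N-dimethylamide F6. Tf2O and 2,4,6-collidine in 1,2-dichloroethane generate the vinylketeniminium ion, which cyclizes to the cyclobutaniminium triflate F7. Aqueous NaHCO3 hydrolysis returns to the route at 16. The diastereomer separation is still needed.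

Step 18. Acylation of three neighbouring hindered hydroxyls may stop short of the triester, excess base may deprotonate the enone at its γ-methyl group, and the angeloyl double bonds may isomerize from Z to E under forcing conditions. The fallback sets out from 22 and builds the double bonds on esters already in place. Esterification with 2-[bis(2,2,2-trifluoroethoxy)phosphoryl]propanoic acid (EDC·HCl, DMAP, CH2Cl2) gives the tris(phosphonopropanoate) F8. Still–Gennari olefination with acetaldehyde (KN(SiMe3)2, 18-crown-6, THF, −78 °C) is Z-selective and returns to the route at 24.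

**Further compounds**

F1 | step 15 | (1R,5R,7R)-7-[(3R)-3-hydroxy-2-methylpent-4-yn-2-yl]-2-methyl-6-methylidenebicyclo[3.1.1]hept-2-ene | C#C[C@@H](O)C(C)(C)[C@@H]1[C@H]2CC=C(C)[C@@H]1C2=C
F2 | step 15 | 4-methyl-4-[(1R,5R,7R)-2-methyl-6-methylidenebicyclo[3.1.1]hept-2-en-7-yl]pent-1-yn-3-one | C#CC(=O)C(C)(C)[C@@H]1[C@H]2CC=C(C)[C@@H]1C2=C
F3 | step 15 | longipina-2,8-dien-7-one (ring stereocentres as in 20) | C=1C(=O)C(C)(C)[C@@H]2[C@H]3CC=C(C)[C@@H]2[C@@]3(C)C=1
F4 | step 15 | (7R)-longipina-2,8-dien-7-ol (1-deoxo analogue of 21) | C=1[C@@H](O)C(C)(C)[C@@H]2[C@H]3CC=C(C)[C@@H]2[C@@]3(C)C=1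
F5 | step 15 | (7R)-7-[(tert-butyldiphenylsilyl)oxy]longipina-2,8-diene (1-deoxo analogue of 20) | C=1[C@@H](O[Si](c4ccccc4)(c4ccccc4)C(C)(C)C)C(C)(C)[C@@H]2[C@H]3CC=C(C)[C@@H]2[C@@]3(C)C=1
F6 | step 11 | N,N-dimethylamide of acid 13 | I/C=C\[C@@H](O[Si](c1ccccc1)(c1ccccc1)C(C)(C)C)C(C)(C)/C=C/CC/C(C)=C/C(=O)N(C)C
F7 | step 11 | N,N-dimethyliminium triflate of ketone 16 | I/C=C\[C@@H](O[Si](c3ccccc3)(c3ccccc3)C(C)(C)C)C(C)(C)[C@@H]1[C@H]2CCC(=C)[C@@H]1C2=[N+](C)C.[O-]S(=O)(=O)C(F)(F)F
F8 | step 18 | 7,8,9-tris{2-[bis(2,2,2-trifluoroethoxy)phosphoryl]propanoate} of triol 22 | CC(P(=O)(OCC(F)(F)F)OCC(F)(F)F)C(=O)O[C@@H]1[C@@H](OC(=O)C(C)P(=O)(OCC(F)(F)F)OCC(F)(F)F)C(C)(C)[C@@H]2[C@H]3C(=O)C=C(C)[C@@H]2[C@@]3(C)[C@@H]1OC(=O)C(C)P(=O)(OCC(F)(F)F)OCC(F)(F)F
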